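The route rests on making the 3(2H)-furanone last, by a transannular, gold-catalysed 5-endo-dig addition of the tertiary C4 hydroxyl to C1 of a ten-membered ynone (C3=O, C2≡C1). One operation forges the O–C1 bond, the C1=C2 enol ether and the 1,4-oxygen bridge across the ten-membered carbocycle C1–C10. It exploits the 1,4-relationship of O4 and C1 through the C3 carbonyl, which also polarises the alkyne. The precursor, a 6,12-lactone-fused cyclodec-1-yn-3-one carrying all five stereocentres, comes from two fragments joined by an indium Barbier reaction (C7–C8) and closed by a chromium-mediated alkynyl–aldehyde addition (C2–C3).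

Key step: step 18

Remark on locants: germacrane numbering is used for all compounds (ring C1–C10; C11–C13 on C7, C12 being the lactone carbonyl closed on O6; C14 the methylene on C10; C15 the methyl on C4).
Assumption: the facial sense of the iridium catalyst in step 4 is assigned by analogy with related alcohol allylations; the antipodal ligand would be used if the analogy does not hold.

Step 1
Reactants: 1 (R)-citramalic acid
Product: 2 (2R)-2-methylbutane-1,2,4-triol
Conditions: BH3·SMe2, B(OMe)3, THF, 0 °C to rt; MeOH quench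
Reagents that add atoms: none
Why: Borane reduction of both carboxylic acids should give the triol without touching the quaternary carbinol centre C4, which is bought with the starting material.

Step 2
Reactants: 2 (2R)-2-methylbutane-1,2,4-triol
Product: 3 2-[(4R)-2,2,4-trimethyl-1,3-dioxolan-4-yl]ethan-1-ol
Conditions: Me2C(OMe)2, TsOH (cat.), acetone, rt
Reagents that add atoms: 2,2-dimethoxypropane COC(C)(C)OC
Why: Thermodynamic acetonide formation should close the five-membered 1,3-dioxolane on the 1,2-diol (favoured over the 1,3-dioxane) and leave the C6 primary alcohol free.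

Step 3
Reactants: 4 methyl 2-(hydroxymethyl)prop-2-enoate
Product: 5 methyl 2-{[(tert-butoxycarbonyl)oxy]methyl}prop-2-enoate
Conditions: Boc2O, DMAP (cat.), CH2Cl2, 0 °C to rt
Reagents that add atoms: di-tert-butyl dicarbonate CC(C)(C)OC(=O)OC(=O)OC(C)(C)C
Why: DMAP-catalysed O-acylation of the allylic alcohol should give the allylic carbonate that serves as allyl donor in step 4.

Step 4
Reactants: 3 2-[(4R)-2,2,4-trimethyl-1,3-dioxolan-4-yl]ethan-1-ol; 5 methyl 2-{[(tert-butoxycarbonyl)oxy]methyl}prop-2-enoate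
Product: 8 (5R)-3-methylidene-5-{[(4R)-2,2,4-trimethyl-1,3-dioxolan-4-yl]methyl}oxolan-2-one, via aldehyde 6 (not isolated), via hydroxy ester 7 (not isolated)
Conditions: [Ir(cod)Cl]2 (2.5 mol%), (R)-SEGPHOS (5 mol%), 4-cyano-3-nitrobenzoic acid (10 mol%), Cs2CO3 (20 mol%), THF, 70 °C
Reagents that add atoms: none
Why: In this iridium-catalysed transfer-hydrogenative 2-(alkoxycarbonyl)allylation the alcohol is dehydrogenated to aldehyde 6, the chiral π-allyliridium adds to it under catalyst control of the new C6 centre (ligand enantiomer chosen for 5R), and the alkoxide of 7 lactonises on the methyl ester.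

Step 5
Reactants: 8 (5R)-3-methylidene-5-{[(4R)-2,2,4-trimethyl-1,3-dioxolan-4-yl]methyl}oxolan-2-one
Product: 9 (5S)-3-(bromomethyl)-5-{[(4R)-2,2,4-trimethyl-1,3-dioxolan-4-yl]methyl}furan-2(5H)-one
Conditions: NBS (1.05 equiv), AIBN (cat.), PhCF3, 80 °C
Reagents that add atoms: N-bromosuccinimide O=C1CCC(=O)N1Br
Why: In this Wohl–Ziegler allylic bromination, hydrogen abstraction at the ring CH2 (C7) gives an allyl radical that should take bromine at the exocyclic terminus C13, moving the double bond into the ring as the more stable conjugated butenolide without involving C6.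

Step 6
Reactants: 10 (2Z)-3-methylpent-2-en-4-yn-1-ol
Product: 11 [(2R,3S)-3-ethynyl-3-methyloxiran-2-yl]methanol
Conditions: Ti(OiPr)4 (10 mol%), D-(−)-diethyl tartrate (12 mol%), tBuOOH, 4 Å MS, CH2Cl2, −20 °C
Reagents that add atoms: tert-butyl hydroperoxide CC(C)(C)OO
Why: In this Sharpless asymmetric epoxidation the D-(−)-tartrate complex should deliver oxygen to the face that makes C9 (oxirane C2) R, which fixes the C9–O configuration of the target (the C10 centre is erased in step 7).

Step 7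
Reactants: 11 [(2R,3S)-3-ethynyl-3-methyloxiran-2-yl]methanol
Product: 12 (2S)-3-methylidenepent-4-yne-1,2-diol
Conditions: Et2AlCl, LiTMP (gives Et2Al(TMP), 4 equiv), toluene, 0 °C; aq. Rochelle salt
Reagents that add atoms: none
Why: In this aluminium amide-mediated epoxide-to-allylic-alcohol isomerisation, aluminium activates the tertiary propargylic C10–O bond and the amide removes a proton from the methyl group (cis to H9), which should give the 10(14)-methylene with the C9–O bond and its configuration intact.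

Step 8
Reactants: 12 (2S)-3-methylidenepent-4-yne-1,2-diol
Product: 13 (4S)-4-(but-1-en-3-yn-2-yl)-2-(4-methoxyphenyl)-1,3-dioxolane (both acetal epimers)
Conditions: 4-MeOC6H4CH(OMe)2, PPTS (cat.), CH2Cl2, rt
Reagents that add atoms: 4-methoxybenzaldehyde dimethyl acetal COC(OC)c1ccc(OC)cc1
Why: Acid-catalysed transacetalisation should give the p-methoxybenzylidene acetal of the 1,2-diol; the acetal epimers are inconsequential.

Step 9
Reactants: 13 (4S)-4-(but-1-en-3-yn-2-yl)-2-(4-methoxyphenyl)-1,3-dioxolane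
Product: 14 (2S)-2-[(4-methoxyphenyl)methoxy]-3-methylidenepent-4-yn-1-ol
Conditions: DIBAL-H (3 equiv), CH2Cl2, −78 to 0 °C
Reagents that add atoms: none
Why: In this regioselective reductive acetal opening, aluminium binds the less hindered primary oxygen, that C–O bond breaks and hydride reduces the oxocarbenium ion, so the PMB ether should end on the secondary O9 with the primary alcohol free.

Step 10
Reactants: 14 (2S)-2-[(4-methoxyphenyl)methoxy]-3-methylidenepent-4-yn-1-ol
Product: 15 (2S)-2-[(4-methoxyphenyl)methoxy]-3-methylidenepent-4-ynal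
Conditions: Dess–Martin periodinane, NaHCO3, CH2Cl2, 0 °C; used at once
Reagents that add atoms: none
Why: Buffered Dess–Martin oxidation should give the α-alkoxy aldehyde under non-basic conditions that spare the acidic, doubly activated C9–H.

Step 11
Reactants: 9 (5S)-3-(bromomethyl)-5-{[(4R)-2,2,4-trimethyl-1,3-dioxolan-4-yl]methyl}furan-2(5H)-one; 15 (2S)-2-[(4-methoxyphenyl)methoxy]-3-methylidenepent-4-ynal
Product: 17 (4S,5S)-4-{(1S,2S)-1-hydroxy-2-[(4-methoxyphenyl)methoxy]-3-methylidenepent-4-yn-1-yl}-3-methylidene-5-{[(4R)-2,2,4-trimethyl-1,3-dioxolan-4-yl]methyl}oxolan-2-one, via allylindium 16 (not isolated)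
Conditions: In powder, THF/H2O (3:1), rt
Reagents that add atoms: none
Why: In this indium-mediated Barbier allylation the ring-locked (E)-allylindium 16 should attack through C7 anti to the C6 side chain (6,7-trans lactone) in a closed chair transition state (7,8-anti), matched by indium chelation between the aldehyde and PMB-ether oxygens (8,9-syn), so C7 and C8 are set here and the α-methylene lactone is regenerated by allylic transposition.

Step 12
Reactants: 17 (4S,5S)-4-{(1S,2S)-1-hydroxy-2-[(4-methoxyphenyl)methoxy]-3-methylidenepent-4-yn-1-yl}-3-methylidene-5-{[(4R)-2,2,4-trimethyl-1,3-dioxolan-4-yl]methyl}oxolan-2-one; 18 angelic acid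
Product: 20 (1S,2S)-2-[(4-methoxyphenyl)methoxy]-3-methylidene-1-[(2S,3R)-4-methylidene-5-oxo-2-{[(4R)-2,2,4-trimethyl-1,3-dioxolan-4-yl]methyl}oxolan-3-yl]pent-4-yn-1-yl (2Z)-2-methylbut-2-enoate, via mixed anhydride 19 (not isolated)
Conditions: 2,4,6-Cl3C6H2COCl, Et3N, toluene, rt; then 17, 75 °C
Reagents that add atoms: none
Why: This Yamaguchi-type esterification through mixed anhydride 19, run without a nucleophilic catalyst, should keep the (Z)-geometry of the angelate, and only the C8 hydroxyl is free to react.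

Step 13
Reactants: 20 (1S,2S)-2-[(4-methoxyphenyl)methoxy]-3-methylidene-1-[(2S,3R)-4-methylidene-5-oxo-2-{[(4R)-2,2,4-trimethyl-1,3-dioxolan-4-yl]methyl}oxolan-3-yl]pent-4-yn-1-yl (2Z)-2-methylbut-2-enoate
Product: 21 (1S,2S)-5-iodo-2-[(4-methoxyphenyl)methoxy]-3-methylidene-1-[(2S,3R)-4-methylidene-5-oxo-2-{[(4R)-2,2,4-trimethyl-1,3-dioxolan-4-yl]methyl}oxolan-3-yl]pent-4-yn-1-yl (2Z)-2-methylbut-2-enoate
Conditions: NIS, AgNO3 (10 mol%), acetone, rt, dark
Reagents that add atoms: N-iodosuccinimide O=C1CCC(=O)N1I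
Why: Silver-catalysed electrophilic iodination of the terminal alkyne (through the silver acetylide) should give the 1-iodoalkyne needed for chromium insertion.

Step 14
Reactants: 21 (1S,2S)-5-iodo-2-[(4-methoxyphenyl)methoxy]-3-methylidene-1-[(2S,3R)-4-methylidene-5-oxo-2-{[(4R)-2,2,4-trimethyl-1,3-dioxolan-4-yl]methyl}oxolan-3-yl]pent-4-yn-1-yl (2Z)-2-methylbut-2-enoate
Product: 22 (1S,2S)-1-{(2S,3R)-2-[(2R)-2,3-dihydroxy-2-methylpropyl]-4-methylidene-5-oxooxolan-3-yl}-5-iodo-2-[(4-methoxyphenyl)methoxy]-3-methylidenepent-4-yn-1-yl (2Z)-2-methylbut-2-enoate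
Conditions: AcOH/H2O/THF (3:1:1), 45 °C
Reagents that add atoms: none
Why: Mild acid hydrolysis should remove the terminal acetonide while the PMB ether, both esters and the iodoalkyne survive.

Step 15
Reactants: 22 (1S,2S)-1-{(2S,3R)-2-[(2R)-2,3-dihydroxy-2-methylpropyl]-4-methylidene-5-oxooxolan-3-yl}-5-iodo-2-[(4-methoxyphenyl)methoxy]-3-methylidenepent-4-yn-1-yl (2Z)-2-methylbut-2-enoate
Product: 23 (1S,2S)-1-{(2S,3R)-2-[(2R)-2-hydroxy-2-methyl-3-oxopropyl]-4-methylidene-5-oxooxolan-3-yl}-5-iodo-2-[(4-methoxyphenyl)methoxy]-3-methylidenepent-4-yn-1-yl (2Z)-2-methylbut-2-enoate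
Conditions: TEMPO (20 mol%), PhI(OAc)2, CH2Cl2, rt
Reagents that add atoms: none
Why: TEMPO/oxoammonium oxidation should take the primary C3 alcohol to the aldehyde; the tertiary C4 hydroxyl cannot be oxidised and the aldehyde has no α-hydrogen to epimerise.

Step 16
Reactants: 23 (1S,2S)-1-{(2S,3R)-2-[(2R)-2-hydroxy-2-methyl-3-oxopropyl]-4-methylidene-5-oxooxolan-3-yl}-5-iodo-2-[(4-methoxyphenyl)methoxy]-3-methylidenepent-4-yn-1-yl (2Z)-2-methylbut-2-enoate
Product: 25 (4R,6S,7R,8S,9S)-3,4-dihydroxy-9-[(4-methoxyphenyl)methoxy]-8-[(2Z)-2-methylbut-2-enoyloxy]germacra-10(14),11(13)-dien-1-yn-12,6-olide (both C3 epimers), via alkynylchromium 24 (not isolated)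
Conditions: CrCl2 (8 equiv), NiCl2 (1 mol%), THF, rt, slow addition to ca. 2 mM
Reagents that add atoms: none
Why: In this Nozaki–Hiyama–Kishi-type ring closure, chromium(II) inserts into the C–I bond to give alkynylchromium(III) 24, which should add chemoselectively to the aldehyde and close the ten-membered carbocycle (a closure type established for strained nine- and ten-membered cycloalkynes); both C3 epimers converge in step 17.

Step 17
Reactants: 25 (4R,6S,7R,8S,9S)-3,4-dihydroxy-9-[(4-methoxyphenyl)methoxy]-8-[(2Z)-2-methylbut-2-enoyloxy]germacra-10(14),11(13)-dien-1-yn-12,6-olide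
Product: 26 (4R,6S,7R,8S,9S)-4-hydroxy-9-[(4-methoxyphenyl)methoxy]-8-[(2Z)-2-methylbut-2-enoyloxy]-3-oxogermacra-10(14),11(13)-dien-1-yn-12,6-olide
Conditions: activated MnO2, CH2Cl2, rt
Reagents that add atoms: none
Why: Manganese dioxide should oxidise the secondary propargylic C3 alcohol to the conjugated ynone and leave the tertiary C4 alcohol and the protected O9 untouched.

Step 18
Reactants: 26 (4R,6S,7R,8S,9S)-4-hydroxy-9-[(4-methoxyphenyl)methoxy]-8-[(2Z)-2-methylbut-2-enoyloxy]-3-oxogermacra-10(14),11(13)-dien-1-yn-12,6-olide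
Product: 27 (4R,6S,7R,8S,9S)-1,4-epoxy-9-[(4-methoxyphenyl)methoxy]-8-[(2Z)-2-methylbut-2-enoyloxy]-3-oxogermacra-1,10(14),11(13)-trien-12,6-olide
Conditions: (4-CF3C6H4)3PAuCl (5 mol%), AgOTf (5 mol%), toluene, rt
Reagents that add atoms: none
Why: Cationic gold(I) coordinates the C1≡C2 bond of the ynone, the tertiary C4 hydroxyl adds to C1 (the β-carbon of the C3 carbonyl) in an anti-oxyauration, and protodeauration at C2 releases the enol ether and the catalyst. The closest known reaction type is the metal- or amine-promoted cycloisomerisation of α′-hydroxy ynones to 3(2H)-furanones, run here transannularly. The one ring formed (O–C4–C3–C2–C1) closes in the 5-endo-dig mode, which should be favoured because O4 and C1 already sit 1,4 across C3 inside the ten-membered ring and the closure relieves the bending strain of the endocyclic alkyne. No stereocentre is created: C4 keeps the configuration brought in with (R)-citramalic acid because its C–O bond is not broken, and the other four centres are remote from the reacting atoms. The step needs O-attack at C1 rather than C2 and no reaction at the two 1,1-disubstituted alkenes or the angelate; this is secured by the carbonyl polarisation of the alkyne, by the fact that O4 could reach C2 only through a 4-exo closure, and by the PMB group on O9, which would otherwise be a 5-endo competitor at C2.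

Step 19
Reactants: 27 (4R,6S,7R,8S,9S)-1,4-epoxy-9-[(4-methoxyphenyl)methoxy]-8-[(2Z)-2-methylbut-2-enoyloxy]-3-oxogermacra-1,10(14),11(13)-trien-12,6-olide
Product: 28 (4R,6S,7R,8S,9S)-1,4-epoxy-9-hydroxy-8-[(2Z)-2-methylbut-2-enoyloxy]-3-oxogermacra-1,10(14),11(13)-trien-12,6-olide (CNP0120053.1)
Conditions: DDQ, CH2Cl2/pH 7 buffer (10:1), 0 °C
Reagents that add atoms: none
Why: Oxidative PMB cleavage (benzylic hydride abstraction, hydrolysis of the oxocarbenium ion) should free the C9 hydroxyl under neutral conditions that avoid acyl migration and spare the lactone, angelate and furanone.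

Compound list
1 | (R)-citramalic acid, (2R)-2-hydroxy-2-methylbutanedioic acid | OC(=O)C[C@@](C)(O)C(=O)O | starting material
2 | (2R)-2-methylbutane-1,2,4-triol | OCC[C@@](C)(O)CO | intermediate
3 | 2-[(4R)-2,2,4-trimethyl-1,3-dioxolan-4-yl]ethan-1-ol | OCC[C@@]1(C)OC(C)(C)OC1 | intermediate
4 | methyl 2-(hydroxymethyl)prop-2-enoate | C=C(CO)C(=O)OC | starting material
5 | methyl 2-{[(tert-butoxycarbonyl)oxy]methyl}prop-2-enoate | C=C(COC(=O)OC(C)(C)C)C(=O)OC | intermediate
6 | 2-[(4R)-2,2,4-trimethyl-1,3-dioxolan-4-yl]acetaldehyde | O=CC[C@@]1(C)OC(C)(C)OC1 | intermediate (not isolated)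
7 | methyl (4R)-4-hydroxy-2-methylidene-5-[(4R)-2,2,4-trimethyl-1,3-dioxolan-4-yl]pentanoate | C=C(C[C@@H](O)C[C@@]1(C)OC(C)(C)OC1)C(=O)OC | intermediate (not isolated)
8 | (5R)-3-methylidene-5-{[(4R)-2,2,4-trimethyl-1,3-dioxolan-4-yl]methyl}oxolan-2-one | C=C1C(=O)O[C@@H](C[C@@]2(C)OC(C)(C)OC2)C1 | intermediate
9 | (5S)-3-(bromomethyl)-5-{[(4R)-2,2,4-trimethyl-1,3-dioxolan-4-yl]methyl}furan-2(5H)-one | BrCC1=C[C@H](C[C@@]2(C)OC(C)(C)OC2)OC1=O | intermediate
10 | (2Z)-3-methylpent-2-en-4-yn-1-ol | C#C/C(C)=C\CO | starting material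
11 | [(2R,3S)-3-ethynyl-3-methyloxiran-2-yl]methanol | OC[C@@H]1[C@](C)(C#C)O1 | intermediate
12 | (2S)-3-methylidenepent-4-yne-1,2-diol | OC[C@@H](O)C(=C)C#C | intermediate
13 | (4S)-4-(but-1-en-3-yn-2-yl)-2-(4-methoxyphenyl)-1,3-dioxolane (acetal epimers) | C#CC(=C)[C@H]1COC(c2ccc(OC)cc2)O1 | intermediate
14 | (2S)-2-[(4-methoxyphenyl)methoxy]-3-methylidenepent-4-yn-1-ol | OC[C@@H](OCc1ccc(OC)cc1)C(=C)C#C | intermediate
15 | (2S)-2-[(4-methoxyphenyl)methoxy]-3-methylidenepent-4-ynal | O=C[C@@H](OCc1ccc(OC)cc1)C(=C)C#C | intermediate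
16 | allylindium species from 9, drawn as the C13 dibromoindium compound | Br[In](Br)CC1=C[C@H](C[C@@]2(C)OC(C)(C)OC2)OC1=O | intermediate (not isolated)
17 | (4S,5S)-4-{(1S,2S)-1-hydroxy-2-[(4-methoxyphenyl)methoxy]-3-methylidenepent-4-yn-1-yl}-3-methylidene-5-{[(4R)-2,2,4-trimethyl-1,3-dioxolan-4-yl]methyl}oxolan-2-one (C7 reads S here only because the CIP ranking changes with the free C8 hydroxyl) | C=C1C(=O)O[C@@H](C[C@@]2(C)OC(C)(C)OC2)[C@@H]1[C@H](O)[C@@H](OCc3ccc(OC)cc3)C(=C)C#C | intermediate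
18 | angelic acid, (2Z)-2-methylbut-2-enoic acid | C/C=C(/C)C(=O)O | starting material
19 | (2Z)-2-methylbut-2-enoic 2,4,6-trichlorobenzoic anhydride | C/C=C(/C)C(=O)OC(=O)c1c(Cl)cc(Cl)cc1Cl | intermediate (not isolated)
20 | (1S,2S)-2-[(4-methoxyphenyl)methoxy]-3-methylidene-1-[(2S,3R)-4-methylidene-5-oxo-2-{[(4R)-2,2,4-trimethyl-1,3-dioxolan-4-yl]methyl}oxolan-3-yl]pent-4-yn-1-yl (2Z)-2-methylbut-2-enoate | C=C1C(=O)O[C@@H](C[C@@]2(C)OC(C)(C)OC2)[C@@H]1[C@H](OC(=O)/C(C)=C\C)[C@@H](OCc3ccc(OC)cc3)C(=C)C#C | intermediate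
21 | 5-iodoalkyne of 20 | C=C1C(=O)O[C@@H](C[C@@]2(C)OC(C)(C)OC2)[C@@H]1[C@H](OC(=O)/C(C)=C\C)[C@@H](OCc3ccc(OC)cc3)C(=C)C#CI | intermediate
22 | (1S,2S)-1-{(2S,3R)-2-[(2R)-2,3-dihydroxy-2-methylpropyl]-4-methylidene-5-oxooxolan-3-yl}-5-iodo-2-[(4-methoxyphenyl)methoxy]-3-methylidenepent-4-yn-1-yl (2Z)-2-methylbut-2-enoate | C=C1C(=O)O[C@@H](C[C@@](C)(O)CO)[C@@H]1[C@H](OC(=O)/C(C)=C\C)[C@@H](OCc2ccc(OC)cc2)C(=C)C#CI | intermediate
23 | (1S,2S)-1-{(2S,3R)-2-[(2R)-2-hydroxy-2-methyl-3-oxopropyl]-4-methylidene-5-oxooxolan-3-yl}-5-iodo-2-[(4-methoxyphenyl)methoxy]-3-methylidenepent-4-yn-1-yl (2Z)-2-methylbut-2-enoate | C=C1C(=O)O[C@@H](C[C@@](C)(O)C=O)[C@@H]1[C@H](OC(=O)/C(C)=C\C)[C@@H](OCc2ccc(OC)cc2)C(=C)C#CI | intermediate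
24 | alkynylchromium(III) dichloride from 23 | C=C1C(=O)O[C@@H](C[C@@](C)(O)C=O)[C@@H]1[C@H](OC(=O)/C(C)=C\C)[C@@H](OCc2ccc(OC)cc2)C(=C)C#C[Cr](Cl)Cl | intermediate (not isolated)
25 | (4R,6S,7R,8S,9S)-3,4-dihydroxy-9-[(4-methoxyphenyl)methoxy]-8-[(2Z)-2-methylbut-2-enoyloxy]germacra-10(14),11(13)-dien-1-yn-12,6-olide (C3 epimers) | C=C1C(=O)O[C@H]2C[C@@](C)(O)C(O)C#CC(=C)[C@H](OCc3ccc(OC)cc3)[C@@H](OC(=O)/C(C)=C\C)[C@H]12 | intermediate
26 | (4R,6S,7R,8S,9S)-4-hydroxy-9-[(4-methoxyphenyl)methoxy]-8-[(2Z)-2-methylbut-2-enoyloxy]-3-oxogermacra-10(14),11(13)-dien-1-yn-12,6-olide | C=C1C(=O)O[C@H]2C[C@@](C)(O)C(=O)C#CC(=C)[C@H](OCc3ccc(OC)cc3)[C@@H](OC(=O)/C(C)=C\C)[C@H]12 | intermediate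
27 | (4R,6S,7R,8S,9S)-1,4-epoxy-9-[(4-methoxyphenyl)methoxy]-8-[(2Z)-2-methylbut-2-enoyloxy]-3-oxogermacra-1,10(14),11(13)-trien-12,6-olide | C=C1C(=O)O[C@H]2C[C@@]3(C)OC(=CC3=O)C(=C)[C@H](OCc4ccc(OC)cc4)[C@@H](OC(=O)/C(C)=C\C)[C@H]12 | intermediate
28 | (4R,6S,7R,8S,9S)-1,4-epoxy-9-hydroxy-8-[(2Z)-2-methylbut-2-enoyloxy]-3-oxogermacra-1,10(14),11(13)-trien-12,6-olide (CNP0120053.1) | C=C1C(=O)O[C@H]2C[C@@]3(C)OC(=CC3=O)C(=C)[C@H](O)[C@@H](OC(=O)/C(C)=C\C)[C@H]12 | target

Total step count: 19
Longest linear sequence: 14 steps (steps 6–10, then 11–19, from 10 to 28)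

Steps most likely to fail (no step carries a new-method label)

1. Step 16. The strained ten-membered cycloalkyne may not close: protodeiodination of the alkynylchromium and intermolecular addition can outrun the transannular approach to the hindered, partly hydrated α-hydroxy aldehyde. The fallback sets out from 20 and comes back at 26, replacing the aldehyde electrophile by an acyl–palladium species and avoiding the iodoalkyne and the separate oxidation. Acetonide hydrolysis of 20 (AcOH/H2O/THF) would give the terminal-alkyne diol F1. TEMPO/PhI(OAc)2 would then give the α-hydroxy aldehyde F2, and Pinnick oxidation (NaClO2, NaH2PO4, 2-methyl-2-butene) the α-hydroxy acid F3. EtSH with EDC would give the S-ethyl thioester F4. A palladium/copper-catalysed thioester–terminal alkyne coupling (PdCl2(dppf), P(2-furyl)3, CuI, Et3N, DMF, 50 °C, high dilution) would close the ring as ynone 26 directly.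

2. Step 11. Configuration at C9 may be lost through enolisation of the β,γ-unsaturated α-alkoxy aldehyde in the aqueous medium, and aldehyde facial selectivity may erode if indium chelation is weak. The fallback sets out from 9 and comes back at 17, replacing the Barbier reaction by an anhydrous allylboration. Palladium-catalysed borylation of 9 (B2pin2, Pd2(dba)3 cat., toluene, 50 °C) would give the allylboronate F5 with boron on the primary terminus C13. Its Sc(OTf)3-catalysed addition to aldehyde 15 (CH2Cl2, −78 °C) through the closed chair with ring-locked (E)-geometry would give 17 after aqueous work-up, with C7 and C8 set by the same ring and chair control.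

3. Step 12. Slow acyl transfer to the hindered C8 hydroxyl may be accompanied by isomerisation of the angeloyl unit to the tigloyl isomer, or by lactone migration to O8 under the hot basic conditions. The fallback sets out from 17 and comes back at 20, building the (Z)-alkene on the molecule instead of transferring it. Acylation of 17 with 2-[bis(2,2,2-trifluoroethoxy)phosphoryl]propanoic acid (DCC, DMAP cat., CH2Cl2, 0 °C) would give the phosphonate ester F6. Still–Gennari olefination with acetaldehyde (KHMDS, 18-crown-6, THF, −78 °C) would then give the (Z)-2-methylbut-2-enoate 20.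

Further compounds
F1 | step 16 | terminal-alkyne diol, acetonide-free analogue of 20 | C=C1C(=O)O[C@@H](C[C@@](C)(O)CO)[C@@H]1[C@H](OC(=O)/C(C)=C\C)[C@@H](OCc2ccc(OC)cc2)C(=C)C#C
F2 | step 16 | terminal-alkyne α-hydroxy aldehyde | C=C1C(=O)O[C@@H](C[C@@](C)(O)C=O)[C@@H]1[C@H](OC(=O)/C(C)=C\C)[C@@H](OCc2ccc(OC)cc2)C(=C)C#C
F3 | step 16 | terminal-alkyne α-hydroxy acid | C=C1C(=O)O[C@@H](C[C@@](C)(O)C(=O)O)[C@@H]1[C@H](OC(=O)/C(C)=C\C)[C@@H](OCc2ccc(OC)cc2)C(=C)C#C
F4 | step 16 | S-ethyl thioester of F3 | C=C1C(=O)O[C@@H](C[C@@](C)(O)C(=O)SCC)[C@@H]1[C@H](OC(=O)/C(C)=C\C)[C@@H](OCc2ccc(OC)cc2)C(=C)C#C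
F5 | step 11 | (5S)-3-[(4,4,5,5-tetramethyl-1,3,2-dioxaborolan-2-yl)methyl]-5-{[(4R)-2,2,4-trimethyl-1,3-dioxolan-4-yl]methyl}furan-2(5H)-one | CC1(C)OB(CC2=C[C@H](C[C@@]3(C)OC(C)(C)OC3)OC2=O)OC1(C)C
F6 | step 12 | 2-[bis(2,2,2-trifluoroethoxy)phosphoryl]propanoate ester of 17 at O8 | C=C1C(=O)O[C@@H](C[C@@]2(C)OC(C)(C)OC2)[C@@H]1[C@H](OC(=O)C(C)P(=O)(OCC(F)(F)F)OCC(F)(F)F)[C@@H](OCc3ccc(OC)cc3)C(=C)C#C
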